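Assumption: the target is the 1′R ester, written as the naphthazarin tautomer with the side chain on the quinone ring; 3,4-dimethylpent-3-enoic acid and the pentane solution of B-allyldiisopinocampheylborane are taken as purchasable.

## Retrosynthetic overview

1. The ester C–O bond at C1′ is cut last: the target comes from the (R)-alcohol and 3,4-dimethylpent-3-enoic acid, and that alcohol from its 5,8-bis(methoxymethyl), 1′-O-silyl quinone by acid unmasking.
2. The quinone comes from a 1-naphthol and that from a 1,4-epoxy-1,4-dihydronaphthalene; the furan oxygen becomes the oxygen on C1 and water supplies the one on C4.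
3. The strategy rests on the ring-fusion carbons C4a and C8a being neighbours flanked by like oxygens on C5 and C8. Ring C4a–C5–C6–C7–C8–C8a is therefore a symmetric 3,6-dioxygenated benzyne, ring C1–C4 with its C2 side chain is a 3-substituted furan, and cutting C1–C8a and C4–C4a needs no regiocontrol.
4. The furan partner comes from furan-3-carbaldehyde by asymmetric allylboration (sets C1′), silylation and cross-metathesis; the aryne precursor comes from bromohydroquinone.
5. Ring order: the furan and benzenoid rings are bought, the carbocycle C1–C2–C3–C4–C4a–C8a closes in the cycloaddition, and it is then aromatised and oxidised to the quinone ring.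

Key step: step 5

## Route

Step 1
Reactants: 1 bromohydroquinone (2-bromobenzene-1,4-diol)
Product: 2 2-bromo-1,4-bis(methoxymethoxy)benzene
Conditions: MOMCl (2.6 equiv), i-Pr2NEt (3 equiv), CH2Cl2, 0 °C → rt, argon
Reagents that add atoms: chloromethyl methyl ether (MOMCl), COCCl
Why: Base-mediated O-alkylation of both phenols by the highly electrophilic α-chloro ether (acetal formation) should be clean; the aryl bromide is inert and no stereocentre is involved.

Step 2
Reactants: 3 furan-3-carbaldehyde
Product: 5 (R)-1-(furan-3-yl)but-3-en-1-ol, via borinate ester 4 (not isolated)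
Conditions: B-allyldiisopinocampheylborane of the (−)-α-pinene series (1 M in pentane), Et2O, −78 °C; then 3 M NaOH, 30% H2O2, 0 °C → rt
Reagents that add atoms: B-allyldiisopinocampheylborane from (−)-α-pinene, C=CCB([C@H]1C[C@H]2C[C@@H]([C@@H]1C)C2(C)C)[C@H]1C[C@H]2C[C@@H]([C@@H]1C)C2(C)C
Why: Brown asymmetric allylboration through a closed chair transition state, in which the isopinocampheyl groups of this reagent series deliver the allyl group to the Re face of the aldehyde and so set C1′ as R (the sense known for aryl and heteroaryl aldehydes); oxidative work-up of the borinate releases the alcohol.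

Step 3
Reactants: 5 (R)-1-(furan-3-yl)but-3-en-1-ol
Product: 6 (R)-tert-butyl{[1-(furan-3-yl)but-3-en-1-yl]oxy}dimethylsilane
Conditions: TBSCl, imidazole, DMF, rt
Reagents that add atoms: tert-butyldimethylsilyl chloride (TBSCl), CC(C)(C)[Si](C)(C)Cl
Why: Standard imidazole-promoted silylation of a secondary alcohol at oxygen, which leaves C1′ untouched and masks the only acidic hydrogen before the amide-base step.

Step 4
Reactants: 6 (R)-tert-butyl{[1-(furan-3-yl)but-3-en-1-yl]oxy}dimethylsilane; 7 2-methylbut-2-ene
Product: 8 (R)-tert-butyl{[1-(furan-3-yl)-4-methylpent-3-en-1-yl]oxy}dimethylsilane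
Conditions: second-generation Grubbs catalyst (H2IMes)(PCy3)Cl2Ru=CHPh (3 mol %), 2-methylbut-2-ene/CH2Cl2, 35 °C, sealed vessel
Reagents that add atoms: none
Why: Ruthenium-catalysed olefin cross-metathesis of the terminal alkene with excess 2-methylbut-2-ene should cap the chain as the isopropylidene terminus with loss of propene; the product alkene carries two identical methyls, so no E/Z question arises, and the furan, silyl ether and C1′ are inert to the carbene.

Step 5
Reactants: 2 2-bromo-1,4-bis(methoxymethoxy)benzene; 8 (R)-tert-butyl{[1-(furan-3-yl)-4-methylpent-3-en-1-yl]oxy}dimethylsilane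
Product: 11 2-[(1R)-1-(tert-butyldimethylsilyloxy)-4-methylpent-3-en-1-yl]-5,8-bis(methoxymethoxy)-1,4-dihydro-1,4-epoxynaphthalene as the pair of bridgehead epimers (1S,4R epimer drawn; the 1R,4S epimer is carried along), via aryllithium 9 (not isolated), via aryne 10 (not isolated)
Conditions: lithium 2,2,6,6-tetramethylpiperidide (LiTMP, 1.6 equiv) added slowly to 2 (1.5 equiv) and 8 (1.0 equiv), THF, −78 → 0 °C; aq. NH4Cl
Reagents that add atoms: none
Why: LiTMP removes the ring hydrogen of 2 that sits between bromine and a methoxymethoxy group (the most acidic and best-coordinated site), aryllithium 9 loses LiBr on warming, and the strained triple bond of the symmetric aryne 10 is taken up by the 2- and 5-positions of the furan of 8 in a concerted suprafacial [4+2] cycloaddition. The closest known reaction type is the trapping of 3,6-dialkoxybenzynes, made from 2-bromo-1,4-dialkoxybenzenes and amide bases, by furans to give 5,8-dialkoxy-1,4-epoxy-1,4-dihydronaphthalenes. The carbocycle C1–C2–C3–C4–C4a–C8a is closed intermolecularly, both new bonds (C1–C8a and C4–C4a) being made in the one cycloaddition event across the furan diene. The bridgehead centres C1 and C4 are fixed relative to each other by the one-atom oxygen bridge, while their sense relative to C1′ is not controlled by the remote silyloxy centre, so both epimers are expected and both are carried on because C1 and C4 become sp2 carbons in step 6. No regiocontrol is required, since the two oxygen groups flanking the triple bond are identical and either orientation of the furan gives the same constitution. What the step does need is chemoselectivity, namely cycloaddition faster than an ene reaction of the aryne with the trisubstituted alkene, than amide addition to the aryne and than metalation of the furan α-hydrogens, and this is secured by the high diene reactivity of the furan, the bulk of the amide and its slow addition to a mixture of both partners at −78 °C; the substrate carries no ester and no acidic stereocentre at this stage.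

Step 6
Reactants: 11 2-[(1R)-1-(tert-butyldimethylsilyloxy)-4-methylpent-3-en-1-yl]-5,8-bis(methoxymethoxy)-1,4-dihydro-1,4-epoxynaphthalene (both bridgehead epimers)
Product: 12 2-[(1R)-1-(tert-butyldimethylsilyloxy)-4-methylpent-3-en-1-yl]-5,8-bis(methoxymethoxy)naphthalen-1-ol
Conditions: [Rh(CO)2Cl]2 (2.5 mol %), ClCH2CH2Cl, 50 °C
Reagents that add atoms: none
Why: Monovalent rhodium should insert into the strained allylic, benzylic bridgehead C–O bond and, after hydride migration, release the keto tautomer that aromatises to the naphthol (the known rhodium-catalysed isomerisation of 1,4-epoxy-1,4-dihydronaphthalenes to 1-naphthols); C4–O cleavage is expected to dominate because the allyl unit then ends on the substituted carbon C2, the regioisomeric naphthol from C1–O cleavage would give the same quinone in step 7, both bridgehead centres are erased, and the neutral conditions spare the acetals, the silyl ether and C1′.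

Step 7
Reactants: 12 2-[(1R)-1-(tert-butyldimethylsilyloxy)-4-methylpent-3-en-1-yl]-5,8-bis(methoxymethoxy)naphthalen-1-ol
Product: 14 2-[(1R)-1-(tert-butyldimethylsilyloxy)-4-methylpent-3-en-1-yl]-5,8-bis(methoxymethoxy)naphthalene-1,4-dione, via hydroquinone 13 (not isolated)
Conditions: PhI(OAc)2 (2.2 equiv), MeCN–H2O (2:1), 0 °C
Reagents that add atoms: water, O
Why: Hypervalent-iodine oxidation of a para-unsubstituted 1-naphthol: the phenol binds to the trivalent iodine centre, water attacks C4, the quinol tautomerises to hydroquinone 13 and a second equivalent of oxidant gives the 1,4-quinone, while the trisubstituted alkene, the silyl ether and the acetals should be untouched at 0 °C.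

Step 8
Reactants: 14 2-[(1R)-1-(tert-butyldimethylsilyloxy)-4-methylpent-3-en-1-yl]-5,8-bis(methoxymethoxy)naphthalene-1,4-dione
Product: 15 (R)-5,8-dihydroxy-2-(1-hydroxy-4-methylpent-3-en-1-yl)naphthalene-1,4-dione
Conditions: 2 M aq. H2SO4–THF (1:4), rt → 40 °C, argon, dark
Reagents that add atoms: none
Why: Aqueous acid with a non-nucleophilic counter-ion (no chloride that could add to the quinone) should hydrolyse both aryl methoxymethyl acetals and the secondary silyl ether in one operation; only O–CH2 and O–Si bonds break, so the C1′–O bond and its R configuration are untouched.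

Step 9
Reactants: 15 (R)-5,8-dihydroxy-2-(1-hydroxy-4-methylpent-3-en-1-yl)naphthalene-1,4-dione; 16 3,4-dimethylpent-3-enoic acid
Product: 18 (R)-1-(5,8-dihydroxy-1,4-dioxo-1,4-dihydronaphthalen-2-yl)-4-methylpent-3-en-1-yl 3,4-dimethylpent-3-enoate (CNP0163639.1), via O-acylisourea 17 (not isolated)
Conditions: DCC (1.5 equiv), DMAP (0.2 equiv), 16 (1.3 equiv), CH2Cl2, 0 °C → rt, dark
Reagents that add atoms: none
Why: Steglich esterification, in which DCC turns 16 into O-acylisourea 17 and DMAP relays the acyl group to the secondary C1′ hydroxyl with retention (the C1′–O bond is not broken); the two peri-phenols should stay unreacted because they are locked in hydrogen bonds to the quinone carbonyls, and the tetrasubstituted β,γ-double bond of the acid has no driving force to move into conjugation.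

## Compound list

1 | bromohydroquinone (2-bromobenzene-1,4-diol) | Oc1ccc(O)c(Br)c1 | starting material
2 | 2-bromo-1,4-bis(methoxymethoxy)benzene | COCOc1ccc(OCOC)c(Br)c1 | intermediate
3 | furan-3-carbaldehyde | O=Cc1ccoc1 | starting material
4 | (R)-1-(furan-3-yl)but-3-en-1-yl diisopinocampheylborinate (not isolated) | C=CC[C@@H](OB([C@H]1C[C@H]2C[C@@H]([C@@H]1C)C2(C)C)[C@H]1C[C@H]2C[C@@H]([C@@H]1C)C2(C)C)c1ccoc1 | intermediate
5 | (R)-1-(furan-3-yl)but-3-en-1-ol | C=CC[C@@H](O)c1ccoc1 | intermediate
6 | (R)-tert-butyl{[1-(furan-3-yl)but-3-en-1-yl]oxy}dimethylsilane | C=CC[C@@H](O[Si](C)(C)C(C)(C)C)c1ccoc1 | intermediate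
7 | 2-methylbut-2-ene | CC=C(C)C | starting material
8 | (R)-tert-butyl{[1-(furan-3-yl)-4-methylpent-3-en-1-yl]oxy}dimethylsilane | CC(C)=CC[C@@H](O[Si](C)(C)C(C)(C)C)c1ccoc1 | intermediate
9 | [2-bromo-3,6-bis(methoxymethoxy)phenyl]lithium (not isolated) | COCOc1ccc(OCOC)c(Br)c1[Li] | intermediate
10 | 3,6-bis(methoxymethoxy)benzyne (not isolated) | COCOC1=CC=C(OCOC)C#C1 | intermediate
11 | 2-[(1R)-1-(tert-butyldimethylsilyloxy)-4-methylpent-3-en-1-yl]-5,8-bis(methoxymethoxy)-1,4-dihydro-1,4-epoxynaphthalene, pair of bridgehead epimers (1S,4R epimer drawn) | CC(C)=CC[C@@H](O[Si](C)(C)C(C)(C)C)C1=C[C@H]2O[C@@H]1c1c(OCOC)ccc(OCOC)c12 | intermediate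
12 | 2-[(1R)-1-(tert-butyldimethylsilyloxy)-4-methylpent-3-en-1-yl]-5,8-bis(methoxymethoxy)naphthalen-1-ol | CC(C)=CC[C@@H](O[Si](C)(C)C(C)(C)C)c1ccc2c(OCOC)ccc(OCOC)c2c1O | intermediate
13 | 2-[(1R)-1-(tert-butyldimethylsilyloxy)-4-methylpent-3-en-1-yl]-5,8-bis(methoxymethoxy)naphthalene-1,4-diol (not isolated) | CC(C)=CC[C@@H](O[Si](C)(C)C(C)(C)C)c1cc(O)c2c(OCOC)ccc(OCOC)c2c1O | intermediate
14 | 2-[(1R)-1-(tert-butyldimethylsilyloxy)-4-methylpent-3-en-1-yl]-5,8-bis(methoxymethoxy)naphthalene-1,4-dione | CC(C)=CC[C@@H](O[Si](C)(C)C(C)(C)C)C1=CC(=O)c2c(OCOC)ccc(OCOC)c2C1=O | intermediate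
15 | (R)-5,8-dihydroxy-2-(1-hydroxy-4-methylpent-3-en-1-yl)naphthalene-1,4-dione | CC(C)=CC[C@@H](O)C1=CC(=O)c2c(O)ccc(O)c2C1=O | intermediate
16 | 3,4-dimethylpent-3-enoic acid | CC(C)=C(C)CC(=O)O | starting material
17 | N,N′-dicyclohexyl-O-(3,4-dimethylpent-3-enoyl)isourea (not isolated) | CC(C)=C(C)CC(=O)OC(=NC1CCCCC1)NC1CCCCC1 | intermediate
18 | (R)-1-(5,8-dihydroxy-1,4-dioxo-1,4-dihydronaphthalen-2-yl)-4-methylpent-3-en-1-yl 3,4-dimethylpent-3-enoate (CNP0163639.1) | CC(C)=CC[C@@H](OC(=O)CC(C)=C(C)C)C1=CC(=O)c2c(O)ccc(O)c2C1=O | target

## Summary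

Total step count: 9. Longest linear sequence: 8 steps (furan-3-carbaldehyde 3 to target 18, steps 2–9).

Steps most likely to fail:

Step 5. The amide base may metalate the furan α-positions or add to the aryne, and the aryne may be consumed in an ene reaction with the trisubstituted alkene, so that little cycloadduct forms. Fallback: the aryne is released by halogen–lithium exchange, not by deprotonation in the presence of the furan. Compound 2 alone is lithiated with lithium diisopropylamide (LDA) in THF at −78 °C and quenched with I2 to give 2-bromo-3-iodo-1,4-bis(methoxymethoxy)benzene F1. Then n-BuLi is added at −78 °C to a mixture of F1 and 8 in toluene; fast iodine–lithium exchange regenerates aryllithium 9 without any free amide, LiBr is lost, and aryne 10 is trapped by the furan to rejoin the route at 11.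

Step 8. While the free side-chain alcohol stands in acid, the hydroxyl may cyclise onto the protonated prenyl alkene, or C1′ may ionise through the naphthazarin tautomer with loss of configuration; acetal cleavage may stay incomplete if the acid is kept mild enough to avoid this. Fallback: unmasking in two orthogonal stages with the side-chain oxygen kept silylated while Lewis acid is present. From 14, TMSOTf/2,2′-bipyridyl in CH2Cl2 at 0 °C followed by water converts both aryl acetals into phenols and leaves the alkyl silyl ether, giving (R)-2-[1-(tert-butyldimethylsilyloxy)-4-methylpent-3-en-1-yl]-5,8-dihydroxynaphthalene-1,4-dione F2. HF·pyridine in THF/pyridine at 0 °C then removes the silyl group and rejoins the route at 15.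

Step 9. The phenols may be acylated in competition, the O-acylisourea may rearrange to the N-acylurea, or the β,γ-double bond may migrate under base, giving mixtures that are hard to separate from the strongly coloured product. Fallback: acylation before the phenols are unveiled. From 14, HF·pyridine (THF/pyridine, 0 °C) removes only the silyl ether to give (R)-2-(1-hydroxy-4-methylpent-3-en-1-yl)-5,8-bis(methoxymethoxy)naphthalene-1,4-dione F3. Its single hydroxyl is esterified with 16 (DCC, DMAP, CH2Cl2, 0 °C) to give (R)-1-[5,8-bis(methoxymethoxy)-1,4-dioxo-1,4-dihydronaphthalen-2-yl]-4-methylpent-3-en-1-yl 3,4-dimethylpent-3-enoate F4. Aprotic acetal cleavage with TMSOTf/2,2′-bipyridyl in CH2Cl2 at 0 °C, then water, frees both phenols and arrives directly at 18.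

Further compounds
F1 | step 5 | 2-bromo-3-iodo-1,4-bis(methoxymethoxy)benzene | COCOc1ccc(OCOC)c(I)c1Br
F2 | step 8 | (R)-2-[1-(tert-butyldimethylsilyloxy)-4-methylpent-3-en-1-yl]-5,8-dihydroxynaphthalene-1,4-dione | CC(C)=CC[C@@H](O[Si](C)(C)C(C)(C)C)C1=CC(=O)c2c(O)ccc(O)c2C1=O
F3 | step 9 | (R)-2-(1-hydroxy-4-methylpent-3-en-1-yl)-5,8-bis(methoxymethoxy)naphthalene-1,4-dione | CC(C)=CC[C@@H](O)C1=CC(=O)c2c(OCOC)ccc(OCOC)c2C1=O
F4 | step 9 | (R)-1-[5,8-bis(methoxymethoxy)-1,4-dioxo-1,4-dihydronaphthalen-2-yl]-4-methylpent-3-en-1-yl 3,4-dimethylpent-3-enoate | CC(C)=CC[C@@H](OC(=O)CC(C)=C(C)C)C1=CC(=O)c2c(OCOC)ccc(OCOC)c2C1=O
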